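**Plan**
1. Numbering: naphthalene A has C1 (biaryl carbon), C2‑OH, C4‑OMe, C5‑OMe, C7‑CH3; naphthalene B has C1' (biaryl carbon), C2'‑CH3, C3'‑H, C4'‑OH, C5'‑OMe, C6'‑OH; ring B1 is C1'–C2'–C3'–C4'–C4a'–C8a'.
2. Retrosynthesis: the biaryl bond is never cut. With a benzyl ester placed on C3', ring B1 is opened at C2'–C3' and C1'–C8a'; then the alkyne–arene bond C1–C1' (Sonogashira) and C3'–C4' (Claisen) are cut.
3. Enabling feature: aryl‑bearing C1' and methyl‑bearing C2' are neighbours, so together they are the two carbons of a prop‑1‑ynyl group on C1 of naphthalene A, and C3'–C4'–C4a'–C8a' is an aroylacetate.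
4. Forward: bromo keto ester 6 (4 steps) and alkyne 21 (8 steps) are joined in step 13, which builds ring B1. The second ring of naphthalene A comes from anionic closure of an ortho‑allyl benzamide, and O2 from C–H borylation/oxidation. Hydrogenolysis, decarboxylation and pivalate removal finish the route.
5. Stereochemistry: the target has no stereocentre; the hindered C1–C1' axis is formed without control.

Key step: step 13

Remark on the chemistry: the target SMILES carries no axial descriptor, so the racemic mixture of atropisomers is taken as the goal.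

**Step 1**
Reactants: 1 methyl 2,3‑dihydroxybenzoate
Product: 2 methyl 3‑(benzyloxy)‑2‑hydroxybenzoate
Conditions: BnBr (1.0 equiv), K2CO3 (1.1 equiv), DMF, rt
Reagents that add atoms: benzyl bromide, BrCc1ccccc1
Why: Williamson etherification; the 2‑OH is held in a hydrogen bond to the ester carbonyl, so one equivalent of carbonate should ionise and alkylate the 3‑OH.

**Step 2**
Reactants: 2 methyl 3‑(benzyloxy)‑2‑hydroxybenzoate
Product: 3 methyl 3‑(benzyloxy)‑2‑methoxybenzoate
Conditions: MeI (2 equiv), K2CO3 (2 equiv), DMF, 50 °C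
Reagents that add atoms: iodomethane, CI
Why: Williamson methylation of the remaining chelated phenol, which should need only gentle heating with excess iodomethane.

**Step 3**
Reactants: 3 methyl 3‑(benzyloxy)‑2‑methoxybenzoate; 4 benzyl acetate
Product: 5 benzyl 3‑[3‑(benzyloxy)‑2‑methoxyphenyl]‑3‑oxopropanoate
Conditions: 4 (2 equiv), LiN(SiMe3)2 (3.2 equiv), THF, −78 °C; then 3, −78 → −20 °C; 1 M HCl quench
Reagents that add atoms: none
Why: crossed Claisen condensation; the preformed lithium enolate of benzyl acetate acylates on the non‑enolisable aryl ester, and excess amide base keeps the product as its enolate, which should suppress a second addition and ester exchange by methoxide.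

**Step 4**
Reactants: 5 benzyl 3‑[3‑(benzyloxy)‑2‑methoxyphenyl]‑3‑oxopropanoate
Product: 6 benzyl 2‑bromo‑3‑[3‑(benzyloxy)‑2‑methoxyphenyl]‑3‑oxopropanoate (racemic, configurationally labile)
Conditions: NBS (1.02 equiv), NH4OAc (10 mol%), Et2O, rt, dark
Reagents that add atoms: N‑bromosuccinimide, O=C1CCC(=O)N1Br
Why: electrophilic alpha‑bromination of the enolised beta‑keto ester; one equivalent should stop at the monobromide, and the acyl‑deactivated ring and the benzylic positions are not attacked under ionic conditions.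

**Step 5**
Reactants: 7 2‑methoxy‑4‑methylbenzoic acid
Product: 9 N,N‑diethyl‑2‑methoxy‑4‑methylbenzamide, via acid chloride 8 (not isolated)
Conditions: SOCl2, DMF (cat.), toluene, 70 °C; evaporate; Et2NH, Et3N, CH2Cl2, 0 °C → rt
Reagents that add atoms: diethylamine, CCNCC
Why: acid chloride formation and amidation give the tertiary amide that later serves as directing group and as internal acylating agent.

**Step 6**
Reactants: 9 N,N‑diethyl‑2‑methoxy‑4‑methylbenzamide; 10 allyl bromide
Product: 13 N,N‑diethyl‑2‑methoxy‑4‑methyl‑6‑(prop‑2‑en‑1‑yl)benzamide, via aryllithium 11 (not isolated), via arylmagnesium bromide 12 (not isolated)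
Conditions: s‑BuLi, TMEDA, THF, −78 °C; MgBr2·OEt2; allyl bromide, −78 °C → rt
Reagents that add atoms: none
Why: directed ortho metalation; the diethylamide, a stronger director than methoxy, should guide lithiation to C6, its only free ortho position, and transmetalation to magnesium lets allyl bromide alkylate without halogen–metal exchange.

**Step 7**
Reactants: 13 N,N‑diethyl‑2‑methoxy‑4‑methyl‑6‑(prop‑2‑en‑1‑yl)benzamide
Product: 14 8‑methoxy‑6‑methylnaphthalen‑1‑ol
Conditions: LiN(iPr)2 (2.2 equiv), THF, −78 °C → rt; 1 M HCl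
Reagents that add atoms: none
Why: anionic ring closure of an ortho‑allyl benzamide; the base removes the benzylic allylic proton, the far end of the allyl anion is acylated by the amide with loss of diethylamide, and tautomerisation should give the naphthol.

**Step 8**
Reactants: 14 8‑methoxy‑6‑methylnaphthalen‑1‑ol
Product: 15 1,8‑dimethoxy‑3‑methylnaphthalene
Conditions: NaH, MeI, DMF, 0 °C → rt
Reagents that add atoms: iodomethane, CI
Why: Williamson methylation; NaH breaks the peri hydrogen bond to the neighbouring methoxy group that would slow weaker bases.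

**Step 9**
Reactants: 15 1,8‑dimethoxy‑3‑methylnaphthalene
Product: 17 4,5‑dimethoxy‑7‑methylnaphthalen‑2‑ol, via pinacol boronate 16 (not isolated)
Conditions: [Ir(OMe)(cod)]2 (1.5 mol%), 4,4'‑di‑tert‑butyl‑2,2'‑bipyridine (3 mol%), B2pin2 (1.0 equiv), THF, 80 °C; then 30% H2O2, aq. NaOH, 0 °C
Reagents that add atoms: hydrogen peroxide, OO
Why: sterically governed iridium‑catalysed C–H borylation followed by C–B oxidation in the same flask; the C–H that becomes C2 of naphthalene A is the only one flanked by two hydrogens and not in a peri position, so oxygen should enter meta to the C4 methoxy group.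

**Step 10**
Reactants: 17 4,5‑dimethoxy‑7‑methylnaphthalen‑2‑ol
Product: 18 1‑iodo‑4,5‑dimethoxy‑7‑methylnaphthalen‑2‑ol
Conditions: NIS (1.0 equiv), CH2Cl2, 0 °C, dark
Reagents that add atoms: N‑iodosuccinimide, O=C1CCC(=O)N1I
Why: electrophilic aromatic iodination; C1 is the alpha position ortho to the free OH and para to the C4 methoxy group, the site where 2‑naphthols are halogenated.

**Step 11**
Reactants: 18 1‑iodo‑4,5‑dimethoxy‑7‑methylnaphthalen‑2‑ol
Product: 19 1‑iodo‑4,5‑dimethoxy‑7‑methylnaphthalen‑2‑yl 2,2‑dimethylpropanoate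
Conditions: PivCl, Et3N, DMAP (cat.), CH2Cl2, 0 °C → rt
Reagents that add atoms: pivaloyl chloride, CC(C)(C)C(Cl)=O
Why: DMAP‑catalysed O‑acylation; the pivalate masks the naphthol during the coupling and, unlike a benzyl ether, places no abstractable C–H within reach of the C1' vinyl radical of step 13.

**Step 12**
Reactants: 19 1‑iodo‑4,5‑dimethoxy‑7‑methylnaphthalen‑2‑yl 2,2‑dimethylpropanoate; 20 propyne
Product: 21 4,5‑dimethoxy‑7‑methyl‑1‑(prop‑1‑yn‑1‑yl)naphthalen‑2‑yl 2,2‑dimethylpropanoate
Conditions: propyne (excess), PdCl2(PPh3)2 (5 mol%), CuI (10 mol%), Et3N/THF, sealed tube, 50 °C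
Reagents that add atoms: none
Why: Sonogashira coupling of an aryl iodide with a terminal alkyne; the linear alkyne is the least demanding carbon substituent the crowded C1 can carry, and the tertiary amine should leave the pivalate intact.

**Step 13**
Reactants: 6 benzyl 2‑bromo‑3‑[3‑(benzyloxy)‑2‑methoxyphenyl]‑3‑oxopropanoate; 21 4,5‑dimethoxy‑7‑methyl‑1‑(prop‑1‑yn‑1‑yl)naphthalen‑2‑yl 2,2‑dimethylpropanoate
Product: 23 benzyl 7‑(benzyloxy)‑4‑[2‑(2,2‑dimethylpropanoyloxy)‑4,5‑dimethoxy‑7‑methylnaphthalen‑1‑yl]‑1‑hydroxy‑8‑methoxy‑3‑methylnaphthalene‑2‑carboxylate, via keto tautomer 22 (not isolated)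
Conditions: fac‑Ir(ppy)3 (1 mol%), 6 (1.5 equiv), degassed DMF, blue LEDs (450 nm), rt
Reagents that add atoms: none
Why: The photoexcited trivalent iridium complex reduces the C–Br bond of 6, and the electrophilic keto ester radical at C3' should add to the methyl‑bearing alkyne carbon (C3'–C2') because this gives a linear vinyl radical at C1' conjugated with naphthalene A, which lies perpendicular to the alkene plane. That radical closes ring B1 by 6‑endo‑trig attack on C8a' of the aroyl ring (C1'–C8a', homolytic aromatic substitution); the cyclohexadienyl radical is oxidised by the tetravalent iridium complex formed in the first event, and loss of a proton and enolisation of keto ester 22 give naphthol 23 and HBr. The closest known reaction is the visible‑light photoredox annulation of 2‑bromo aroylacetates with aryl alkyl alkynes to 1‑naphthols. No stereocentre is created and the C1–C1' axis arises as the racemate. Two selectivities are needed: the regiochemistry of alkyne addition, secured by the stability of the aryl‑conjugated vinyl radical, and the site of ring closure, secured because the other ortho carbon of the aroyl ring bears OMe. The pivalate on O2 offers the vinyl radical no hydrogen for a 1,5‑shift and makes the alkyne aryl group less prone to oxidation to a vinyl cation.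

**Step 14**
Reactants: 23 benzyl ester from step 13
Product: 24 4‑[2‑(2,2‑dimethylpropanoyloxy)‑4,5‑dimethoxy‑7‑methylnaphthalen‑1‑yl]‑1,7‑dihydroxy‑8‑methoxy‑3‑methylnaphthalene‑2‑carboxylic acid
Conditions: H2 (1 atm), 10% Pd/C, EtOAc/MeOH, rt
Reagents that add atoms: none
Why: hydrogenolysis cleaves the benzyl ester and the benzyl ether at their unhindered benzylic C–O bonds, so the crowded C3' acid should be freed without attack on its shielded carbonyl; the aryl pivalate, methyl ethers and naphthalene rings are inert at 1 atm.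

**Step 15**
Reactants: 24 hydroxy acid from step 14
Product: 25 1‑(4,6‑dihydroxy‑5‑methoxy‑2‑methylnaphthalen‑1‑yl)‑4,5‑dimethoxy‑7‑methylnaphthalen‑2‑yl 2,2‑dimethylpropanoate
Conditions: degassed DMSO, 130 °C, Ar
Reagents that add atoms: none
Why: thermal protodecarboxylation of an ortho‑hydroxy naphthoic acid, which should react through its beta‑keto acid tautomer in a six‑membered transition state and is helped by the electron‑rich ring.

**Step 16**
Reactants: 25 pivalate from step 15
Product: 26 4,5,5'‑trimethoxy‑2',7‑dimethyl‑[1,1'‑binaphthalene]‑2,4',6'‑triol (CNP0288130.0)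
Conditions: K2CO3, degassed MeOH, 40 °C, Ar; then AcOH
Reagents that add atoms: none
Why: base‑mediated methanolysis (transesterification) of the aryl pivalate, whose naphthoxide is a good leaving group; the methyl ethers are untouched and exclusion of air protects the electron‑rich naphthoxides.

**Compound list**
1 | methyl 2,3‑dihydroxybenzoate | COC(=O)c1cccc(O)c1O | starting material
2 | methyl 3‑(benzyloxy)‑2‑hydroxybenzoate | COC(=O)c1cccc(OCc2ccccc2)c1O | intermediate
3 | methyl 3‑(benzyloxy)‑2‑methoxybenzoate | COC(=O)c1cccc(OCc2ccccc2)c1OC | intermediate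
4 | benzyl acetate | CC(=O)OCc1ccccc1 | starting material
5 | benzyl 3‑[3‑(benzyloxy)‑2‑methoxyphenyl]‑3‑oxopropanoate | O=C(CC(=O)c1cccc(OCc2ccccc2)c1OC)OCc1ccccc1 | intermediate
6 | benzyl 2‑bromo‑3‑[3‑(benzyloxy)‑2‑methoxyphenyl]‑3‑oxopropanoate (racemic) | O=C(OCc1ccccc1)C(Br)C(=O)c1cccc(OCc2ccccc2)c1OC | intermediate
7 | 2‑methoxy‑4‑methylbenzoic acid | COc1cc(C)ccc1C(=O)O | starting material
8 | 2‑methoxy‑4‑methylbenzoyl chloride | COc1cc(C)ccc1C(Cl)=O | intermediate
9 | N,N‑diethyl‑2‑methoxy‑4‑methylbenzamide | CCN(CC)C(=O)c1ccc(C)cc1OC | intermediate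
10 | allyl bromide (3‑bromoprop‑1‑ene) | C=CCBr | starting material
11 | [2‑(diethylcarbamoyl)‑3‑methoxy‑5‑methylphenyl]lithium | [Li]c1cc(C)cc(OC)c1C(=O)N(CC)CC | intermediate
12 | [2‑(diethylcarbamoyl)‑3‑methoxy‑5‑methylphenyl]magnesium bromide | Br[Mg]c1cc(C)cc(OC)c1C(=O)N(CC)CC | intermediate
13 | N,N‑diethyl‑2‑methoxy‑4‑methyl‑6‑(prop‑2‑en‑1‑yl)benzamide | C=CCc1cc(C)cc(OC)c1C(=O)N(CC)CC | intermediate
14 | 8‑methoxy‑6‑methylnaphthalen‑1‑ol | COc1cc(C)cc2cccc(O)c12 | intermediate
15 | 1,8‑dimethoxy‑3‑methylnaphthalene | COc1cc(C)cc2cccc(OC)c12 | intermediate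
16 | 2‑(4,5‑dimethoxy‑7‑methylnaphthalen‑2‑yl)‑4,4,5,5‑tetramethyl‑1,3,2‑dioxaborolane | COc1cc(C)cc2cc(B3OC(C)(C)C(C)(C)O3)cc(OC)c12 | intermediate
17 | 4,5‑dimethoxy‑7‑methylnaphthalen‑2‑ol | COc1cc(C)cc2cc(O)cc(OC)c12 | intermediate
18 | 1‑iodo‑4,5‑dimethoxy‑7‑methylnaphthalen‑2‑ol | COc1cc(C)cc2c(I)c(O)cc(OC)c12 | intermediate
19 | 1‑iodo‑4,5‑dimethoxy‑7‑methylnaphthalen‑2‑yl 2,2‑dimethylpropanoate | COc1cc(C)cc2c(I)c(OC(=O)C(C)(C)C)cc(OC)c12 | intermediate
20 | propyne | CC#C | starting material
21 | 4,5‑dimethoxy‑7‑methyl‑1‑(prop‑1‑yn‑1‑yl)naphthalen‑2‑yl 2,2‑dimethylpropanoate | CC#Cc1c(OC(=O)C(C)(C)C)cc(OC)c2c(OC)cc(C)cc12 | intermediate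
22 | benzyl 7‑(benzyloxy)‑4‑[2‑(2,2‑dimethylpropanoyloxy)‑4,5‑dimethoxy‑7‑methylnaphthalen‑1‑yl]‑8‑methoxy‑3‑methyl‑1‑oxo‑1,2‑dihydronaphthalene‑2‑carboxylate (racemic) | O=C(OCc1ccccc1)C1C(C)=C(c2c(OC(=O)C(C)(C)C)cc(OC)c3c(OC)cc(C)cc23)c2ccc(OCc3ccccc3)c(OC)c2C1=O | intermediate
23 | benzyl 7‑(benzyloxy)‑4‑[2‑(2,2‑dimethylpropanoyloxy)‑4,5‑dimethoxy‑7‑methylnaphthalen‑1‑yl]‑1‑hydroxy‑8‑methoxy‑3‑methylnaphthalene‑2‑carboxylate (racemic axis) | O=C(OCc1ccccc1)c1c(C)c(-c2c(OC(=O)C(C)(C)C)cc(OC)c3c(OC)cc(C)cc23)c2ccc(OCc3ccccc3)c(OC)c2c1O | intermediate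
24 | 4‑[2‑(2,2‑dimethylpropanoyloxy)‑4,5‑dimethoxy‑7‑methylnaphthalen‑1‑yl]‑1,7‑dihydroxy‑8‑methoxy‑3‑methylnaphthalene‑2‑carboxylic acid | O=C(O)c1c(C)c(-c2c(OC(=O)C(C)(C)C)cc(OC)c3c(OC)cc(C)cc23)c2ccc(O)c(OC)c2c1O | intermediate
25 | 1‑(4,6‑dihydroxy‑5‑methoxy‑2‑methylnaphthalen‑1‑yl)‑4,5‑dimethoxy‑7‑methylnaphthalen‑2‑yl 2,2‑dimethylpropanoate | COc1cc(C)cc2c(-c3c(C)cc(O)c4c(OC)c(O)ccc34)c(OC(=O)C(C)(C)C)cc(OC)c12 | intermediate
26 | 4,5,5'‑trimethoxy‑2',7‑dimethyl‑[1,1'‑binaphthalene]‑2,4',6'‑triol (CNP0288130.0, racemic axis) | COc1cc(C)cc2c(-c3c(C)cc(O)c4c(OC)c(O)ccc34)c(O)cc(OC)c12 | target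

**Count**
Total steps: 16. Longest linear sequence: 12 (steps 5–16, from acid 7).

**Steps most likely to fail**

Step 13. The keto ester radical may be lost by hydrogen abstraction from DMF or by dimerisation before it adds to the hindered internal alkyne. The electron‑rich vinyl radical may also be oxidised to a vinyl cation and trapped by the ketone oxygen, which would give a furan. The fallback generates the same C3' radical oxidatively and needs no C–Br bond. Keto ester 5 and alkyne 21 would be heated with trivalent manganese acetate, Mn(OAc)3·2H2O (2.5 equiv), in AcOH at 80 °C. The manganese enolate should deliver the radical continuously, the same two bonds form, and the cyclohexadienyl radical is oxidised by a second equivalent of the manganese salt. This sets out from 5 and 21 and comes back at 23; it passes through no compound outside the route (entry F0).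

Step 9. C–H activation may be slow on the electron‑rich naphthalene, and site control between C2 and the position next to the methoxy group may be incomplete. The fallback puts the C2 oxygen in place before the ring is closed. It sets out from 13. Tsuji–Wacker oxidation (PdCl2, CuCl, O2, DMF/H2O) should give N,N‑diethyl‑2‑methoxy‑4‑methyl‑6‑(2‑oxopropyl)benzamide F1. LiN(iPr)2 in THF then closes the ring by acylation of the methyl ketone enolate on the amide, to give 8‑methoxy‑6‑methylnaphthalene‑1,3‑diol F2. One equivalent of TIPSCl with imidazole should silylate the unhindered hydroxyl, since the other is held in the peri hydrogen bond, to give 8‑methoxy‑6‑methyl‑3‑{[tri(propan‑2‑yl)silyl]oxy}naphthalen‑1‑ol F3. NaH/MeI gives [(4,5‑dimethoxy‑7‑methylnaphthalen‑2‑yl)oxy]tri(propan‑2‑yl)silane F4, and Bu4NF in THF frees the naphthol. The route is rejoined at 17.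

Step 1. Site control between the two hydroxyls may be lost, giving 2‑O‑benzylation or double benzylation. The fallback replaces selective alkylation by selective dealkylation. It sets out from 1. Exhaustive benzylation (BnBr, K2CO3, DMF, 60 °C) gives methyl 2,3‑bis(benzyloxy)benzoate F5. MgBr2·OEt2 in toluene/Et2O at reflux then removes only the benzyl group ortho to the ester, by chelation between the carbonyl and the ether oxygen. The route is rejoined at 2.

**Further compounds**
F0 | step 13 | none | none
F1 | step 9 | N,N‑diethyl‑2‑methoxy‑4‑methyl‑6‑(2‑oxopropyl)benzamide | CC(=O)Cc1cc(C)cc(OC)c1C(=O)N(CC)CC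
F2 | step 9 | 8‑methoxy‑6‑methylnaphthalene‑1,3‑diol | COc1cc(C)cc2cc(O)cc(O)c12
F3 | step 9 | 8‑methoxy‑6‑methyl‑3‑{[tri(propan‑2‑yl)silyl]oxy}naphthalen‑1‑ol | COc1cc(C)cc2cc(O[Si](C(C)C)(C(C)C)C(C)C)cc(O)c12
F4 | step 9 | [(4,5‑dimethoxy‑7‑methylnaphthalen‑2‑yl)oxy]tri(propan‑2‑yl)silane | COc1cc(C)cc2cc(O[Si](C(C)C)(C(C)C)C(C)C)cc(OC)c12
F5 | step 1 | methyl 2,3‑bis(benzyloxy)benzoate | COC(=O)c1cccc(OCc2ccccc2)c1OCc1ccccc1
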